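## Structural features

The target is an ent-labdane: a trans-fused decalin (ring A = C1–C5 and C10, ring B = C5–C10) whose C9 carries a two-carbon chain (C11, C12) ending at the α-carbon C13 of a 2(5H)-furanone (C13=C14, C15H2–O, C16=O). Four contiguous stereocentres line the ring fusion, all R: quaternary C4 (CH3 and CH2OAc = C19), C5 (H), quaternary C10 (CHO = C20) and C9. C19 and C20 are both axial on the same face of ring A, H5 lies on the opposite face, and the C9 chain is equatorial and cis to C20. C8 bears an exocyclic methylene directly beside the C9 stereocentre. The fragile groups are the neopentyl aldehyde (a free 19-hydroxyl would close on it as a lactol), the 8(17)-alkene (it migrates into ring B under acid or metal hydrides and can trap a free 20-hydroxyl as an ether), the butenolide (no hydride, ylide or strong base) and the acetate. The real difficulty is the 1,3-pair of quaternary carbons C4 and C10, whose one-carbon substituents stand syn but at different oxidation levels, with the C5 hydrogen between them on the other face. The key step uses exactly this syn-diaxial C19/C20 pair: the C19 oxygen carries C20 as a carbonate and hands it to C10 when ring B, still an anisole ring fused to a 1-tetralone (C1 carbonyl), is reduced to an enolate centred on C10, the ring methoxy group marking C8 as the future ketone. One consequence governs the later steps: while the 19,20-lactone is closed, ring A (C1–C2–C3) and the lactone bridge (C20–O–C19) flank C5 almost as mirror images, so the C5 hydrogen is set only after the lactone has been opened.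

## Logic of the disconnections

30 is first simplified at its two one-carbon arms: the C20 aldehyde goes back to the primary alcohol of 29, and the C19 O–acetyl bond is cut to give diol 28. These groups come last because neither survives the hydride, enolate and organometallic steps before them. Both arms become the same robust hydroxymethyl group. The forward demand is an acylation that takes C19–OH and leaves the more encumbered C20–OH, then an oxidation neutral enough for the 8(17)-alkene and the butenolide.

From 28 the two O–benzyl bonds are restored (27) and the C8=C17 bond is cut to the C8 ketone 26. The ketone is the handle for all chemistry at C9, and the alkene must be made after the rhodium step that would otherwise isomerise it. The demand is a non-basic methylenation (C9 is epimerisable, the butenolide is acidic) that leaves lactones alone.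

The side chain of 26 is cut at C12–C13 after shifting the ring alkene C13=C14 out to C12=C13 (25). That bond is then the product of a cross-metathesis between the allyl group of 23 and 24. All four butenolide carbons arrive in one commercial piece and C11–C12 needs no functional handle. The demand is metathesis with a 1,1-disubstituted electron-poor alkene, and an isomerisation that moves the double bond into the lactone ring and not along the chain.

23 is cut at C9–C11 and C6=C7 is reintroduced, leading through 21 to enone 20. With C7 vinylic, C9 is the only carbon the base can deprotonate, so the regiochemistry that a saturated 8-ketone would lose is guaranteed. The demand is alkylation at a neopentyl enolate carbon, 1,4-reduction that spares the terminal alkene, and equilibration of C9 to the equatorial epimer.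

The C5–H bond of 20 is cut by moving the alkene to C5=C6 and masking the C8 carbonyl as its methyl enol ether, giving 18. This is where C5 becomes stereogenic, and it is placed here because in 18 the two axial ether arms on C4 and C10 shield one face. Hydrogenating C5=C6 in a compound that still holds the lactone would offer no such bias. The demand is protonation at C5 opposite the arms, under conditions that also let the trans-fused isomer win thermodynamically.

Removing the two benzyl ethers gives 17, and raising C20 to the acid level and joining it to the C19 oxygen gives lactone 16. C19 and C20 are now tied in one ring that records their syn relationship. The forward demand is a hydride that opens the lactone without touching the enol ether, and a protection that lasts to step 20.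

C1 is re-oxidised: 16 comes from 15 (C1=C2), 15 from enol triflate 14, and 14 from ketone 13. The C1 carbonyl is not part of the target, but it is what makes the aromatic precursor reducible to a C10 enolate, so it is removed straight after it has done its work. The triflate route suits a hindered neopentyl ketone because C2 holds the only enolisable hydrogens. The diimide must then discriminate the disubstituted C1=C2 from two trisubstituted alkenes.

The C10–C20 bond of 13 is cut and ring B is re-aromatised, giving aryl ketone 11 with C20 sitting on the C19 oxygen as a methyl carbonate. One ring, one quaternary stereocentre and all sp3 character of ring B disappear in a single operation. The demand is that reduction gives the enolate at C10 and that this acylates itself faster than it is protonated. The configuration needs no further control because the tether reaches one face only.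

11 is cut at the O–C20 bond into alcohol 9 and 10, and 9 is traced through diol 8 to keto ester 7 by redox adjustment. Reducing the hindered ester needs a reagent that also reduces the ketone, so the benzylic alcohol must be re-oxidised selectively.

The aryl–C1 bond of 7 is cut (Friedel–Crafts transform) to acid 6, obtained from racemic 4 through salt 5. Ring A opens to an acyclic arylglutarate. The ring must close ortho to the quaternary carbon, the only position within reach, and the enantiomers must separate as salts.

4 is the half-ester of 3, and 3 is cut at C3–C4 (Michael transform) into 1 and 2. The quaternary carbon is thus made from a tertiary benzylic ester carbon and an acrylate. The demand is selective hydrolysis of the unhindered ester. The stereocentre is formed racemic and resolved one step later.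

## Other disconnections considered

Alternative 1: The cut removes C5–C10 and C8–C9 together, and with them ring A, leaving the open-chain triene aldehyde A1. Forward, heating A1 (or mild Lewis acid activation of the aldehyde) lets the 2-methylene aldehyde (C9=C10) add across the 1-silyloxydiene (C5=C6–C7=C8) to give the trans-fused octalin aldehyde A2.
- In favour: two rings, two C–C bonds and the C5/C10 pair form in one thermal step. C20 arrives as the aldehyde and C1 never bears oxygen, so the C1 deoxygenation and the late C20 redox steps of the chosen plan disappear. On these two counts the alternative is better. A concerted cycloaddition is also better precedented than the reductive acylation, which is new.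
- Against: the tether forces C5, the diene terminus remote from the silyloxy group and the one with the larger HOMO coefficient, to bond to the α-carbon C10 of the enal and not to its β-carbon C9, against the electronic preference. Both new bonds form at or beside quaternary carbons. The syn C19/C20 relationship depends on facial discrimination by an acyclic quaternary C4 whose methyl and methoxycarbonyl groups differ little in size, and the trans fusion depends on one of two chair-like tether arrangements.
- Comparison: in the chosen plan the C4/C10 relationship is locked by a covalent bridge. A1 needs its own enantioselective entry to C4 (equal to the resolution used here), and after A2 the C8 oxidation, C6=C7 reduction and C9 chain remain (equal task at C9). The step count would be similar or slightly lower, the stereochemical reliability lower.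

Alternative 2: The cut removes C4–CH3 and C5–C6. Forward, a methyl Grignard reagent adds to enone A3 under CuBr·SMe2 with a chiral diphosphine and the magnesium enolate is trapped by an allyl halide, giving A4.
- In favour: C4 is created by asymmetric catalysis with no resolution, which is better than the chosen plan. Two C–C bonds form in one flask, and the reaction type has firm precedent (also better).
- Against: A4 holds only ring A with C4 and C5. C10 is still a carbonyl carbon, so the hardest centre (quaternary C10 with C20 syn to C19), all of ring B and C9 remain, to be built by two successive bond formations at one carbon with only ring sterics as guide. Methyl is the least selective Grignard reagent for β,β-disubstituted enones in this catalysis. The allyl group must enter cis to the bulky silyloxymethyl group and trans to methyl, against the usual steric course of enolate trapping, and equilibration at C5 helps little because the two C4 groups are of similar effective size.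
- Comparison: better on enantioselective entry and on precedent, equal in carrying an oxygenated C19 arm from the start, weaker in postponing the real difficulty. More steps follow the key step than in the chosen plan.

Alternative 3: The cut removes C9–C10. Forward, a secondary amine condenses with the ring A aldehyde A5, the enamine carbon C10 adds to C9 of the tethered (E)-enoate in a 6-exo-trig Michael closure, and hydrolysis returns the aldehyde in A6.
- In favour: quaternary C10 is made with C20 already at the aldehyde level, and the same step fixes C9 with its first two chain carbons. There is no regiochemical problem at C9, no C1 oxygen, and C8 arrives masked. On these points it is better than the chosen plan, and the closure is an ordinary polar step.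
- Against: enamines of α-branched aldehydes form slowly and are weak nucleophiles, and a simple enoate is a weak acceptor. The required face of C10 is the one that places C20 1,3-diaxial to the silyloxymethyl arm on C4, the more hindered approach, and only the chair preference of the forming ring enforces it. A5 needs C4 and C5 set beforehand (for instance through A4), and the C12 ester of A6 still has to be turned into the butenolide while the aldehyde is protected.
- Comparison: equal or better on oxidation-state economy at C20 and C1, weaker on stereocontrol at C10 (steric bias against a tether), and longer overall.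

Key step: step 8

Remark on the chemistry: labdane numbering is used for all bicyclic compounds; the face of the decalin that carries C19 and C20 is called the lower face, and H5 and H9 of the target lie on the upper face.

Assumption: the salt of the (R)-acid with one enantiomer of 1-phenylethylamine is taken to be the less soluble diastereomer; a trial crystallisation settles the choice of amine enantiomer.

## Route

Step 1
Reactants: 1 methyl 2-(4-methoxyphenyl)propanoate; 2 methyl acrylate
Product: 3 dimethyl 2-(4-methoxyphenyl)-2-methylpentanedioate (racemic)
Conditions: KOtBu (0.1 equiv), t-BuOH/THF, 0 → 23 °C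
Reagents that add atoms: none
Why: Base-catalysed Michael addition of the benzylic ester enolate to the acrylate forms C3–C4 and the quaternary carbon; the adduct enolate is more basic than the arylpropanoate enolate, so the base turns over, and the quaternary product cannot add a second time.

Step 2
Reactants: 3 dimethyl 2-(4-methoxyphenyl)-2-methylpentanedioate
Product: 4 5-methoxy-4-(4-methoxyphenyl)-4-methyl-5-oxopentanoic acid (racemic)
Conditions: LiOH·H2O (1.05 equiv), THF/MeOH/H2O, 0 °C; 1 M HCl
Reagents that add atoms: lithium hydroxide, [Li+].[OH-]
Why: Saponification; the unhindered chain ester is hydrolysed far faster than the ester on the quaternary benzylic carbon, so one equivalent of hydroxide should give the mono-acid.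

Step 3
Reactants: 4 racemic 5-methoxy-4-(4-methoxyphenyl)-4-methyl-5-oxopentanoic acid
Product: 5 1-phenylethylammonium (R)-5-methoxy-4-(4-methoxyphenyl)-4-methyl-5-oxopentanoate
Conditions: PhCH(CH3)NH2 (0.55 equiv) of the handedness that delivers the (R)-acid as the less soluble salt, i-PrOH/EtOAc, crystallise, recrystallise
Reagents that add atoms: 1-phenylethylamine, CC(N)c1ccccc1
Why: Classical resolution through diastereomeric ammonium salts; half an equivalent of amine should take the better-fitting enantiomer out of solution and recrystallisation raises the purity; the quaternary centre cannot racemise.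

Step 4
Reactants: 5 1-phenylethylammonium salt of the (R)-acid
Product: 7 methyl (R)-6-methoxy-1-methyl-4-oxo-1,2,3,4-tetrahydronaphthalene-1-carboxylate, via free (R)-acid 6 (not isolated)
Conditions: 1 M HCl/EtOAc; then P2O5/MeSO3H (1:10), 45 °C
Reagents that add atoms: none
Why: Intramolecular Friedel–Crafts acylation; the acylium ion can reach only the two equivalent ring positions ortho to the quaternary carbon, which gives the six-membered ketone (C1–C10 bond) with methoxy meta to the new carbonyl, as in the standard closure of 4-(4-methoxyphenyl)butanoic acids; the hindered ester and the stereocentre are spectators.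

Step 5
Reactants: 7 methyl (R)-6-methoxy-1-methyl-4-oxo-1,2,3,4-tetrahydronaphthalene-1-carboxylate
Product: 8 (4R)-4-(hydroxymethyl)-7-methoxy-4-methyl-1,2,3,4-tetrahydronaphthalen-1-ol (both C1 epimers)
Conditions: LiAlH4, THF, 0 → 23 °C; NaOH aq work-up
Reagents that add atoms: none
Why: Hydride reduction of ester and ketone together, since the hindered ester cannot be reduced alone; the carbinol stereocentre at C1 is erased in the next step.

Step 6
Reactants: 8 (4R)-4-(hydroxymethyl)-7-methoxy-4-methyl-1,2,3,4-tetrahydronaphthalen-1-ol
Product: 9 (R)-4-(hydroxymethyl)-7-methoxy-4-methyl-3,4-dihydronaphthalen-1(2H)-one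
Conditions: MnO2 (activated, 15 equiv), CH2Cl2, 23 °C
Reagents that add atoms: none
Why: MnO2 oxidises benzylic alcohols and leaves saturated primary alcohols alone, so the aryl ketone returns while the neopentyl C19 hydroxyl stays free.

Step 7
Reactants: 9 (R)-4-(hydroxymethyl)-7-methoxy-4-methyl-3,4-dihydronaphthalen-1(2H)-one; 10 methyl chloroformate
Product: 11 [(1R)-6-methoxy-1-methyl-4-oxo-1,2,3,4-tetrahydronaphthalen-1-yl]methyl methyl carbonate
Conditions: pyridine, DMAP (cat.), CH2Cl2, 0 °C
Reagents that add atoms: none
Why: O-acylation of the primary alcohol by a chloroformate places C20 on the C19 oxygen; the methyl carbonate is kept because methoxide is the smallest and best alkoxide leaving group for the ring closure that follows.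

Step 8
Reactants: 11 [(1R)-6-methoxy-1-methyl-4-oxo-1,2,3,4-tetrahydronaphthalen-1-yl]methyl methyl carbonate
Product: 13 keto lactone dienol ether (C1 ketone; C5=C6; C8(OMe)=C9; C10–C20(=O)–O–C19 lactone on the lower face), via potassium trienolate 12 (not isolated)
Conditions: K (2.1 equiv), NH3(l)/THF, t-BuOH (1.0 equiv), −78 °C; isoprene; −78 → −33 °C; NH4Cl(s)
Reagents that add atoms: none
Why: Proposed new method: potassium transfers two electrons to the aryl ketone, one equivalent of tert-butanol protonates the dianion at C7 (para to the carbonyl-bearing ring carbon and ortho to methoxy, the site expected for a meta-methoxy aryl carbonyl), and the cross-conjugated enolate 12 is left with its nucleophilic carbon at the former aromatic carbon C10, with methoxy on C8=C9 and the second alkene at C5=C6. The closest known reaction type is the Birch reductive alkylation of 1-tetralones and acetophenones at the ipso carbon with alkyl halides; the new element is that the electrophile is an internal carbonate, so the enolate is acylated. C10 adds to the carbonate carbonyl in a 6-exo-trig acyl substitution that closes the ring C10–C20(=O)–O–C19–C4–C5, and loss of methoxide gives the lactone; should the tetrahedral intermediate expel the C19 alkoxide instead, that alkoxide re-closes on the new methyl ester, so both collapse modes lead to 13. C10 is the only new stereocentre and the tether controls it: the arm on C4 reaches only the face of the planar enolate carbon on which it stands, and allylic strain with H6 already holds this larger C4 substituent perpendicular to the ring plane, above C10. The step needs C-acylation to outrun protonation at C10, which the single equivalent of proton donor and the six-membered intramolecular delivery should secure (O-acylation would require an eight-membered ring). It also needs the aryl ketone to be reduced before the carbonate, which its far lower reduction potential and the metered 2.1 equivalents of metal at −78 °C should secure; isoprene removes any excess before warming so that the new C1 ketone is not reduced. Potassium is preferred to lithium because the looser ion pair favours ring protonation of the ketyl dianion over pinacol coupling and carbonyl reduction.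

Step 9
Reactants: 13 keto lactone dienol ether
Product: 14 C1 enol triflate (C1(OTf)=C2) of the lactone dienol ether
Conditions: KHMDS, THF, −78 °C; PhNTf2, −78 → 0 °C
Reagents that add atoms: N-phenylbis(trifluoromethanesulfonimide), O=S(=O)(N(c1ccccc1)S(=O)(=O)C(F)(F)F)C(F)(F)F
Why: Enol triflate formation; C2 carries the only α-hydrogens of the C1 ketone (C10 is quaternary) and the lactone has none, so a single enolate forms and is sulfonylated on oxygen.

Step 10
Reactants: 14 C1 enol triflate
Product: 15 triene lactone (C1=C2; C5=C6; C8(OMe)=C9)
Conditions: Pd(OAc)2 (5 mol%), PPh3 (10 mol%), Bu3N, HCO2H, DMF, 60 °C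
Reagents that add atoms: none
Why: Palladium-catalysed formate reduction of a vinyl triflate (oxidative addition, formate exchange, decarboxylation, reductive elimination) replaces C1–O by C1–H; the buffered medium spares enol ether, lactone and the other alkenes.

Step 11
Reactants: 15 triene lactone
Product: 16 diene lactone (ring A saturated; C5=C6; C8(OMe)=C9)
Conditions: 2-O2NC6H4SO2NHNH2, Et3N, CH2Cl2, 23 °C
Reagents that add atoms: none
Why: Diimide reduction; diimide transfers hydrogen to the cis-disubstituted C1=C2 far faster than to the trisubstituted C5=C6 or the trisubstituted enol ether, and the basic medium protects the enol ether.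

Step 12
Reactants: 16 diene lactone
Product: 17 19,20-diol dienol ether
Conditions: LiAlH4, THF, 0 → 23 °C; NaOH aq work-up
Reagents that add atoms: none
Why: Hydride reduction of the lactone to the diol opens the bridge, so that from here on the two axial hydroxymethyl arms mark one face of C5; the enol ether survives hydride and the basic work-up.

Step 13
Reactants: 17 19,20-diol dienol ether
Product: 18 19,20-bis(4-methoxybenzyl) ether dienol ether
Conditions: NaH, 4-MeOC6H4CH2Cl, Bu4NI (cat.), DMF, 0 → 23 °C
Reagents that add atoms: 4-methoxybenzyl chloride, COc1ccc(CCl)cc1
Why: Williamson etherification of both neopentyl alkoxides; these ethers withstand amide bases, copper hydride, ruthenium, rhodium and the zinc–titanium reagent, and are removed oxidatively at the end without touching alkene or butenolide.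

Step 14
Reactants: 18 bis(4-methoxybenzyl) ether dienol ether
Product: 20 trans-fused 6-en-8-one bis(4-methoxybenzyl) ether (H5 on the upper face), via β,γ-unsaturated ketone 19 (not isolated)
Conditions: (CO2H)2, THF/H2O, 23 °C; then DBU, toluene, 40 °C
Reagents that add atoms: water, O
Why: Enol ether hydrolysis, then base-mediated migration of C5=C6 into conjugation through the extended dienolate; C5 is protonated on the upper face, opposite the two axial ether arms on C4 and C10, and the trans-fused enone is also the thermodynamic isomer under these equilibrating conditions.

Step 15
Reactants: 20 trans-fused 6-en-8-one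
Product: 21 9-allyl-6-en-8-one (allyl on the upper face, axial)
Conditions: LDA, THF, −78 °C; allyl iodide, DMPU, −78 → −20 °C
Reagents that add atoms: allyl iodide, C=CCI
Why: Kinetic α′-deprotonation of an enone and enolate alkylation; with C7 vinylic, C9 is the only site the amide base deprotonates quickly (the 6-alkylation of isophorone is the model for this neopentyl position), and the allyl group should enter mainly anti to the axial C20 arm, a configuration corrected in step 16.

Step 16
Reactants: 21 9-allyl-6-en-8-one
Product: 23 9-allyl-8-one with the allyl group equatorial on the lower face, via 9-epi ketone 22 (not isolated)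
Conditions: [(Ph3P)CuH]6, toluene, H2O, 23 °C; then NaOMe (cat.), MeOH, 23 °C
Reagents that add atoms: none
Why: Copper hydride conjugate reduction removes C6=C7 without touching the terminal alkene or the carbonyl; methoxide then equilibrates C9 through the C8 enolate to the equatorial allyl epimer, cis to C20, the arrangement favoured in 8-oxolabdanes.

Step 17
Reactants: 23 9-allyl-8-one; 24 α-methylene-γ-butyrolactone
Product: 25 (E)-12-en-16,15-olide 8-ketone (α-alkylidene lactone)
Conditions: 24 (3 equiv), second-generation Hoveyda–Grubbs catalyst RuCl2(SIMes)(=CH-C6H4-2-OiPr) (10 mol%), 2,6-dichloro-1,4-benzoquinone (20 mol%), CH2Cl2, 40 °C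
Reagents that add atoms: none
Why: Olefin cross-metathesis between the terminal alkene and the 1,1-disubstituted alkene of 24 forms C12=C13; the quinone suppresses ruthenium hydride isomerisation of 24, and the E isomer should dominate, although the geometry is erased in step 18.

Step 18
Reactants: 25 (E)-α-alkylidene lactone ketone
Product: 26 13-en-16,15-olide 8-ketone (endocyclic butenolide)
Conditions: RhCl3·3H2O (10 mol%), EtOH, 75 °C
Reagents that add atoms: none
Why: Rhodium hydride-catalysed alkene isomerisation (hydrometalation to the α-rhodio lactone, β-hydride elimination toward C14) moves the exocyclic alkene into the ring to give the more stable butenolide; it precedes methylenation because the same catalyst would pull an 8(17)-alkene into ring B.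

Step 19
Reactants: 26 butenolide 8-ketone
Product: 27 8(17),13-dien-16,15-olide 19,20-bis(4-methoxybenzyl) ether
Conditions: Zn, CH2Br2, TiCl4, THF (reagent aged at 5 °C); CH2Cl2, 0 → 23 °C
Reagents that add atoms: dibromomethane, BrCBr
Why: Takai–Lombardo methylenation; the zinc–titanium methylene reagent is non-basic, so C9 is not epimerised and the butenolide is not deprotonated, and it converts ketones while leaving lactones alone.

Step 20
Reactants: 27 8(17),13-dien-16,15-olide bis(4-methoxybenzyl) ether
Product: 28 19,20-dihydroxy-8(17),13-dien-16,15-olide
Conditions: DDQ, CH2Cl2/pH 7 buffer (10:1), 0 → 23 °C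
Reagents that add atoms: none
Why: Oxidative cleavage of 4-methoxybenzyl ethers by hydride abstraction at the electron-rich benzylic carbon and hydrolysis of the oxocarbenium ion; the electron-poor butenolide and the 1,1-disubstituted alkene do not react, and the buffer keeps acid away from the 20-hydroxyl/8(17)-alkene pair.

Step 21
Reactants: 28 19,20-diol
Product: 29 19-acetoxy-20-hydroxy-8(17),13-dien-16,15-olide
Conditions: AcCl (1.05 equiv), 2,4,6-collidine, CH2Cl2, −78 → −40 °C
Reagents that add atoms: acetyl chloride, CC(=O)Cl
Why: Sterically controlled mono-acylation; C19–OH is flanked by a methyl group and a ring methylene, whereas C20–OH sits in the pocket between C1, C11 and the ring fusion, so a limiting amount of acylating agent should take C19–OH first.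

Step 22
Reactants: 29 19-acetoxy-20-hydroxy compound
Product: 30 (4R,5R,9R,10R)-19-acetoxy-20-oxo-ent-labda-8(17),13-dien-16,15-olide (target)
Conditions: Dess–Martin periodinane, NaHCO3, CH2Cl2, 0 → 23 °C
Reagents that add atoms: none
Why: Dess–Martin oxidation of the neopentyl primary alcohol to the aldehyde under buffered, non-acidic conditions; C20 has no α-hydrogen and the acetate on C19 prevents lactol formation, so the aldehyde should be stable once formed.

## Compound list

1 | methyl 2-(4-methoxyphenyl)propanoate (racemic) | COC(=O)C(C)c1ccc(OC)cc1 | starting material
2 | methyl acrylate | C=CC(=O)OC | starting material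
3 | dimethyl 2-(4-methoxyphenyl)-2-methylpentanedioate (racemic) | COC(=O)CCC(C)(C(=O)OC)c1ccc(OC)cc1 | intermediate
4 | 5-methoxy-4-(4-methoxyphenyl)-4-methyl-5-oxopentanoic acid (racemic) | COC(=O)C(C)(CCC(=O)O)c1ccc(OC)cc1 | intermediate
5 | 1-phenylethylammonium (R)-5-methoxy-4-(4-methoxyphenyl)-4-methyl-5-oxopentanoate (single diastereomer; amine stereochemistry not shown here or in step 3) | COC(=O)[C@](C)(CCC(=O)[O-])c1ccc(OC)cc1.CC([NH3+])c1ccccc1 | intermediate
6 | (R)-5-methoxy-4-(4-methoxyphenyl)-4-methyl-5-oxopentanoic acid | COC(=O)[C@](C)(CCC(=O)O)c1ccc(OC)cc1 | intermediate (not isolated)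
7 | methyl (R)-6-methoxy-1-methyl-4-oxo-1,2,3,4-tetrahydronaphthalene-1-carboxylate (quaternary carbon = C4, ketone = C1) | COC(=O)[C@]1(C)CCC(=O)c2cc(OC)ccc12 | intermediate
8 | (4R)-4-(hydroxymethyl)-7-methoxy-4-methyl-1,2,3,4-tetrahydronaphthalen-1-ol, both C1 epimers | OC[C@]1(C)CCC(O)c2cc(OC)ccc12 | intermediate
9 | (R)-4-(hydroxymethyl)-7-methoxy-4-methyl-3,4-dihydronaphthalen-1(2H)-one | OC[C@]1(C)CCC(=O)c2cc(OC)ccc12 | intermediate
10 | methyl chloroformate | COC(=O)Cl | starting material
11 | [(1R)-6-methoxy-1-methyl-4-oxo-1,2,3,4-tetrahydronaphthalen-1-yl]methyl methyl carbonate | COC(=O)OC[C@]1(C)CCC(=O)c2cc(OC)ccc12 | intermediate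
12 | potassium trienolate of 11 after two-electron reduction and protonation at C7 (C1(O−)=C10, C8(OMe)=C9, C5=C6) | COC(=O)OC[C@]1(C)CCC([O-])=C2C=C(OC)CC=C21.[K+] | intermediate (not isolated)
13 | keto lactone dienol ether: C1 ketone, C5=C6, C8(OMe)=C9, δ-lactone C10–C20(=O)–O–C19–C4 on the lower face, 4-methyl on the upper face | COC1=C[C@@]23C(=O)CC[C@@](C)(COC2=O)C3=CC1 | intermediate
14 | C1 enol triflate of 13 (C1(OSO2CF3)=C2) | COC1=C[C@@]23C(OS(=O)(=O)C(F)(F)F)=CC[C@@](C)(COC2=O)C3=CC1 | intermediate
15 | triene lactone (C1=C2, C5=C6, C8(OMe)=C9; 19,20-lactone) | COC1=C[C@@]23C=CC[C@@](C)(COC2=O)C3=CC1 | intermediate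
16 | diene lactone (ring A saturated, C5=C6, C8(OMe)=C9; 19,20-lactone) | COC1=C[C@@]23CCC[C@@](C)(COC2=O)C3=CC1 | intermediate
17 | 19,20-diol dienol ether (both CH2OH on the lower face; C5=C6, C8(OMe)=C9) | COC1=C[C@]2(CO)CCC[C@@](C)(CO)C2=CC1 | intermediate
18 | 19,20-bis(4-methoxybenzyl) ether of 17 | COC1=C[C@]2(COCc3ccc(OC)cc3)CCC[C@@](C)(COCc3ccc(OC)cc3)C2=CC1 | intermediate
19 | 5-en-8-one 19,20-bis(4-methoxybenzyl) ether (β,γ-unsaturated ketone) | O=C1CC=C2[C@](C)(COCc3ccc(OC)cc3)CCC[C@@]2(COCc3ccc(OC)cc3)C1 | intermediate (not isolated)
20 | trans-fused 6-en-8-one 19,20-bis(4-methoxybenzyl) ether (H5 upper face, C20 lower face) | O=C1C=C[C@@H]2[C@](C)(COCc3ccc(OC)cc3)CCC[C@@]2(COCc3ccc(OC)cc3)C1 | intermediate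
21 | 9-allyl-6-en-8-one, allyl on the upper face (trans to C20) | O=C1C=C[C@@H]2[C@](C)(COCc3ccc(OC)cc3)CCC[C@@]2(COCc3ccc(OC)cc3)[C@H]1CC=C | intermediate
22 | 9-epi 9-allyl-8-one (allyl axial, upper face) | O=C1CC[C@@H]2[C@](C)(COCc3ccc(OC)cc3)CCC[C@@]2(COCc3ccc(OC)cc3)[C@H]1CC=C | intermediate (not isolated)
23 | 9-allyl-8-one, allyl equatorial on the lower face (cis to C20), trans-decalin | O=C1CC[C@@H]2[C@](C)(COCc3ccc(OC)cc3)CCC[C@@]2(COCc3ccc(OC)cc3)[C@@H]1CC=C | intermediate
24 | α-methylene-γ-butyrolactone (3-methylenedihydrofuran-2(3H)-one) | C=C1CCOC1=O | starting material
25 | (E)-12-en-16,15-olide 8-ketone, 19,20-bis(4-methoxybenzyl) ether (α-alkylidene lactone) | O=C1CC[C@@H]2[C@](C)(COCc3ccc(OC)cc3)CCC[C@@]2(COCc3ccc(OC)cc3)[C@@H]1C/C=C1\CCOC1=O | intermediate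
26 | 13-en-16,15-olide 8-ketone, 19,20-bis(4-methoxybenzyl) ether (butenolide) | O=C1CC[C@@H]2[C@](C)(COCc3ccc(OC)cc3)CCC[C@@]2(COCc3ccc(OC)cc3)[C@@H]1CCC1=CCOC1=O | intermediate
27 | 8(17),13-dien-16,15-olide 19,20-bis(4-methoxybenzyl) ether | C=C1CC[C@@H]2[C@](C)(COCc3ccc(OC)cc3)CCC[C@@]2(COCc3ccc(OC)cc3)[C@@H]1CCC1=CCOC1=O | intermediate
28 | 19,20-dihydroxy-ent-labda-8(17),13-dien-16,15-olide | C=C1CC[C@@H]2[C@](C)(CO)CCC[C@@]2(CO)[C@@H]1CCC1=CCOC1=O | intermediate
29 | 19-acetoxy-20-hydroxy-ent-labda-8(17),13-dien-16,15-olide | C=C1CC[C@@H]2[C@](C)(COC(C)=O)CCC[C@@]2(CO)[C@@H]1CCC1=CCOC1=O | intermediate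
30 | (4R,5R,9R,10R)-19-acetoxy-20-oxo-ent-labda-8(17),13-dien-16,15-olide | C=C1CC[C@@H]2[C@](C)(COC(C)=O)CCC[C@@]2(C=O)[C@@H]1CCC1=CCOC1=O | target

## Step count and least certain steps

Total: 22 steps. Longest linear sequence: 22 steps from 1 (2, 10 and 24 are commercial).

Step 8 (key step). The most likely failures are protonation of C10 or over-reduction of the C1 carbonyl outrunning the acyl transfer, loss of the carbonate by ammonolysis, and ring opening of the β-keto lactone by the methoxide that is released. The fallback is a stepwise version built from known operations and sets out from 9. Reduction of 9 with K/NH3/t-BuOH and a cold NH4Cl quench protonates the enolate at C10 and should give the non-conjugated dihydro hydroxy ketone F1. Acylation of its hydroxyl with methyl chloroformate/pyridine gives the dihydro ketone carbonate F2. KHMDS in THF at −78 °C regenerates the same enolate, because the C10 hydrogen, α to the ketone and doubly allylic, is by far the most acidic. On warming it closes onto the carbonate (Dieckmann-type intramolecular acylation) and the route is rejoined at 13.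

Step 18. The double bond may stall, or walk along the chain toward C9 and the C8 carbonyl instead of into the lactone ring, and hydrogen chloride released from the rhodium salt may erode the benzyl ethers. The fallback sets out from 25. Methylenation of the ketone first (Zn/CH2Br2/TiCl4) gives the 8(17)-methylene alkylidene lactone F3. Conjugate reduction with Li[HB(s-Bu)3] and trapping of the lactone enolate with PhSeBr gives the α-phenylselanyl lactone F4. H2O2/pyridine then effects selenoxide syn-elimination into the ring, by analogy with the sulfoxide eliminations used for 3-alkylbutenolides, and the route is rejoined at 27, bypassing 26.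

Step 21. Discrimination between the two primary hydroxyls may be insufficient, or both may be acetylated. The fallback sets out from 28. N-Iodosuccinimide closes the 20-hydroxyl onto the 8(17)-alkene (5-exo iodoetherification, which only C20–OH can reach) to give the 8,20-iodoether F5. Ac2O/DMAP acetylates the one remaining hydroxyl to the iodoether acetate F6. Zinc dust in buffered ethanol reverses the iodoether by reductive β-elimination, returning the alkene and the free 20-hydroxyl, and the route is rejoined at 29.

Step 15. C-Alkylation at the neopentyl enolate carbon may be slow, with O-allylation or proton exchange taking over. The fallback sets out from 20. The potassium enolate is trapped on oxygen with allyl chloroformate to give the allyl dienyl carbonate F7. Pd(PPh3)4 then induces decarboxylative (Tsuji) allylation, which delivers the allyl group to C9 within the ion pair, and the route is rejoined at 21 (either C9 epimer serves).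

Step 14. Migration of the alkene may be incomplete, or protonation at C5 may show poor facial selectivity. The fallback sets out from 18 and stops the hydrolysis at 19. Hydrogen-atom-transfer hydrogenation of C5=C6 (Mn(dpm)3, PhSiH3, t-BuOOH, i-PrOH), which favours the trans-fused product, gives the saturated 8-ketone F8. Kinetic enolisation away from the neopentyl C9 (LDA, Me3SiCl) gives the 7-ene silyl enol ether F9. Saegusa–Ito oxidation with Pd(OAc)2 rejoins the route at 20.

Step 3. The salt may crystallise without useful enrichment, because the stereocentre is three bonds from the carboxylate. The fallback sets out from 4. Cyclisation of the racemic acid with P2O5/MeSO3H gives the racemic tetralone ester F10. Its enantiomers are separated by preparative chromatography on a chiral stationary phase (amylose tris(3,5-dimethylphenylcarbamate), supercritical CO2/MeOH), and the (R)-enantiomer rejoins the route at 7. Its configuration is to be confirmed by X-ray analysis of a heavy-atom derivative.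

## Further compounds

F1 | step 8 | (4R)-4-(hydroxymethyl)-7-methoxy-4-methyl-3,4,6,8a-tetrahydronaphthalen-1(2H)-one (C8a epimers) | OC[C@]1(C)CCC(=O)C2C=C(OC)CC=C12
F2 | step 8 | methyl carbonate of F1 | COC(=O)OC[C@]1(C)CCC(=O)C2C=C(OC)CC=C12
F3 | step 18 | 8(17)-methylene (E)-12-en-16,15-olide 19,20-bis(4-methoxybenzyl) ether | C=C1CC[C@@H]2[C@](C)(COCc3ccc(OC)cc3)CCC[C@@]2(COCc3ccc(OC)cc3)[C@@H]1C/C=C1\CCOC1=O
F4 | step 18 | 13-(phenylselanyl)-8(17)-en-16,15-olide 19,20-bis(4-methoxybenzyl) ether (C13 epimers) | C=C1CC[C@@H]2[C@](C)(COCc3ccc(OC)cc3)CCC[C@@]2(COCc3ccc(OC)cc3)[C@@H]1CCC1([Se]c3ccccc3)CCOC1=O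
F5 | step 21 | 8,20-epoxy-17-iodo-19-hydroxy-13-en-16,15-olide (ether oxygen on the lower face of C8) | IC[C@]12CC[C@@H]3[C@](C)(CO)CCC[C@@]3(CO1)[C@@H]2CCC1=CCOC1=O
F6 | step 21 | 19-acetate of F5 | IC[C@]12CC[C@@H]3[C@](C)(COC(C)=O)CCC[C@@]3(CO1)[C@@H]2CCC1=CCOC1=O
F7 | step 15 | allyl 6,8-dien-8-yl carbonate of 20 (C8(OCO2allyl)=C9, C6=C7) | C=CCOC(=O)OC1=C[C@]2(COCc3ccc(OC)cc3)CCC[C@@](C)(COCc3ccc(OC)cc3)[C@H]2C=C1
F8 | step 14 | trans-fused saturated 8-ketone 19,20-bis(4-methoxybenzyl) ether | O=C1CC[C@@H]2[C@](C)(COCc3ccc(OC)cc3)CCC[C@@]2(COCc3ccc(OC)cc3)C1
F9 | step 14 | 8-(trimethylsilyloxy)-7-ene 19,20-bis(4-methoxybenzyl) ether | C[Si](C)(C)OC1=CC[C@@H]2[C@](C)(COCc3ccc(OC)cc3)CCC[C@@]2(COCc3ccc(OC)cc3)C1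
F10 | step 3 | methyl 6-methoxy-1-methyl-4-oxo-1,2,3,4-tetrahydronaphthalene-1-carboxylate (racemic) | COC(=O)C1(C)CCC(=O)c2cc(OC)ccc12
A1 | alternative 1 | methyl 2-[(1E,3E)-4-(tert-butyldimethylsilyloxy)buta-1,3-dienyl]-6-formyl-2-methylhept-6-enoate (C4 as in the target) | C=C(C=O)CCC[C@@](C)(C(=O)OC)/C=C/C=C/O[Si](C)(C)C(C)(C)C
A2 | alternative 1 | trans-fused octalin aldehyde with C8 silyl ether, C6=C7 and C4 methyl ester | CC(C)(C)[Si](C)(C)O[C@@H]1C=C[C@@H]2[C@](C)(C(=O)OC)CCC[C@@]2(C=O)C1
A3 | alternative 2 | 3-[(tert-butyldiphenylsilyloxy)methyl]cyclohex-2-en-1-one | O=C1C=C(CO[Si](c2ccccc2)(c2ccccc2)C(C)(C)C)CCC1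
A4 | alternative 2 | 2-allyl-3-methyl-3-[(tert-butyldiphenylsilyloxy)methyl]cyclohexanone (C4 and C5 as in the target) | C=CC[C@@H]1[C@](C)(CO[Si](c2ccccc2)(c2ccccc2)C(C)(C)C)CCCC1=O
A5 | alternative 3 | ring A aldehyde with C8 dioxolane and tethered (E)-enoate (C10 epimers) | O=CC1CCC[C@@](C)(CO[Si](C)(C)C(C)(C)C)[C@H]1CCC1(/C=C/C(=O)OC)OCCO1
A6 | alternative 3 | trans-decalin with quaternary C10 aldehyde, C8 dioxolane and C9 CH2CO2Me arm | C12(OCCO1)CC[C@@H]3[C@](C)(CO[Si](C)(C)C(C)(C)C)CCC[C@@]3(C=O)[C@@H]2CC(=O)OC
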